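Which flask ends highest in isomer of the product comes down to where each mole of starting material has gone by 50 min.

| flask | starting material | reagent | remark | time |
|---|---|---|---|---|
| ochre | 0.25 M | 0.375 M | run made earlier |  |
| blue | 0.35 M | 0.375 M | run made earlier |  |
| teal | 0.55 M | 0.375 M | run made earlier |  |
| north | 0.25 M | 0.375 M | everything together at the start | 50 min |
| south-west | 0.25 M (fed, over 40 min) | 0.375 M | all else is in the flask from the start; the feed brings no volume worth counting | 50 min |
| east | 0.25 M | 0.375 M (fed, over 40 min) | all else is in the flask from the start; the feed brings no volume worth counting | 50 min |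
| north-east | 0.25 M (in portions, 2, over 40 min) | 0.375 M | first portion at the start, last at 40 min | 50 min |

| run | time / min | isomer of the product / % | target / % |
|---|---|---|---|
| ochre | 2.50 | 0.8 | 0.8 |
| ochre | 8.00 | 4.6 | 0.9 |
| ochre | 15.0 | 9.8 | 0 |
| ochre | 20.0 | 11.8 | 0.3 |
| ochre | 30.0 | 18.4 | 0.5 |
| blue | 10.0 | 6.5 | 0.3 |
| blue | 20.0 | 12.5 | 0 |
| blue | 30.0 | 18.3 | 0 |
| blue | 40.0 | 23.3 | 0.3 |
| blue | 50.0 | 28.6 | 0 |
| teal | 4.00 | 2.3 | 0.4 |
| teal | 12.0 | 6.6 | 0 |
| teal | 25.0 | 14.4 | 0.5 |
| teal | 40.0 | 23.3 | 0.2 |
| teal | 50.0 | 26.8 | 0 |

(scatter of a reading: 0.5 percentage points)

- the numbers in the tables scatter with a standard deviation of 0.5 percentage points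

* the flask that comes out highest in amount of isomer of the product, in percent of the starting material charged; "all alike" if 1.5 percentage points covers them all (north / south-west / east / north-east / all alike)
* amount of isomer of the product at the end, in percent of the starting material charged, north
* amount of isomer of the product at the end, in percent of the starting material charged, south-west
* amount of isomer of the product at the end, in percent of the starting material charged, east
* amount of isomer of the product at the end, in percent of the starting material charged, north-east

With one reagent taken per starting material, starting material is the limiting reagent in the new flasks, at 0.25 M against 0.375 M of reagent, so the books are kept on it.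

The target entry in ochre reads from 0% to 0.9% against a scatter of 0.5 points, so this reckoning books it at nothing.

The isomer entry comes next. Blue and teal both read 23.3% at 40.0 min, from charges of 0.35 M and 0.55 M, so a mole of starting material seems to run on its own clock, first order. At 50 min they read 28.6% and 26.8%, which gives a batch entry:

isomer of the product, north: 27.7%
starting material left, north: 72.3%

A mole added late has less time, so the fed flasks need one more quantity. The exposure share is the mean time a mole of starting material spends in the flask, divided by the batch time. For a first-order entry, while conversion stays low, the rate constant cancels in this ratio. South-west's steady feed has the same mean as north-east's portions, which stand in the flask for 50 min and 10.0 min: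

exposure share = (time less half the feed time) / time = 0.600
isomer of the product, south-west and north-east: 16.6%

East holds its starting material from the start, so this reckoning books east like north. That is uncertain, since ochre, blue and teal each hold reagent at 0.375 M.

The forecast names north: north 28.2%, south-west 17.6%, east 27.5%, north-east 17.2%. Its south-west and north-east stand above the reckoning here, and of east it says “so north is the safest pick”.

Highest comes out north: north 28.2%, south-west 17.3%, east 26.2%, north-east 16.9%.

    reagent ⇌ dormant form (K = 0.830, k = 0.0160 min⁻¹)
    starting material ⇌ tight pair (K = 0.0520, k = 0.00840 min⁻¹)
    reagent + loose pair → isomer of the product (k = 7.90 M⁻¹ min⁻¹)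
    reagent + tight pair ⇌ target (K = 1.00 M⁻¹, k = 6.20 M⁻¹ min⁻¹)
    tight pair ⇌ loose pair (K = 0.560, k = 2.70 min⁻¹)

North's books close at 70.5% starting material, 28.2% isomer of the product, 0.763% tight pair, 0.330% loose pair and 0.138% target. The exposure share times north's result gives 16.9%, and north-east holds 16.9%. Left until 80 min, north-east has a share of 0.750; with north's first-order curve carried to that time this gives 30.9%, and that flask holds 31.7%.

The numbers in the tables were computed for substances that don't exist; noise was put on by code.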